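## Retrosynthetic overview
1. Target 21 ⇒ aldehyde 17. The 2-methylprop-1-enyl group is put on last, by Wittig olefination with Ph3P=CMe2.
2. 17 ⇒ aryl ether 15. The C-a–C-c bond forms when a tethered enol ether attacks a benzylic cation; this closes the central pyran A.
3. 15 ⇒ alcohol 9 (21 heavy atoms) + chloride 14 (17 heavy atoms). The C-b–O–aryl bond forms by SNAr; this is the union of the two halves.
4. 9 ⇒ N-methylflindersine 7 by Jacobsen epoxidation (sets C-b) and methanolysis. 14 ⇒ Vilsmeier chloroformylation and methoxymethylene Wittig. Both halves come from quinolone 4.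
5. Ring order: the quinolone ring (4, used for both halves), then pyran B (oxa-6π, step 2), then pyran A (step 9).

Atom labels: C-a = CH bearing the isobutenyl group (R in 21). C-b = ring-fusion O–CH (S). C-c = ring-fusion CH bearing quinolone B (S).

Assumption: the (S,S)-Mn(salen) catalyst is taken to give the (3S,4S)-epoxide of 7, by analogy with 2,2-dimethylchromenes; if the sense were opposite, the (R,R)-catalyst would be used.

## Route

Step 1
Reactants: 1 N-methylaniline; 2 malonic acid
Product: 4 4-hydroxy-1-methylquinolin-2(1H)-one, via N-methyl-N-phenylmalonamic acid 3 (not isolated)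
Conditions: POCl3 (2 equiv), 95 °C; then ice–water
Reagents that add atoms: none
Why: N-acylation followed by POCl3-promoted intramolecular Friedel–Crafts acylation (classical 4-hydroxy-2-quinolone synthesis) builds the heterocycle used in both halves; no stereocentre is formed.

Step 2
Reactants: 4 4-hydroxy-1-methylquinolin-2(1H)-one; 5 3-methylbut-2-enal (prenal)
Product: 7 N-methylflindersine (2,2,6-trimethyl-2H-pyrano[3,2-c]quinolin-5(6H)-one), via 3-(3-methylbut-2-enylidene)quinolinedione 6 (not isolated)
Conditions: ethylenediammonium diacetate (10 mol %), 4 Å MS, toluene, 90 °C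
Reagents that add atoms: none
Why: Knoevenagel condensation at C-3 gives a 1-oxatriene that closes at once by oxa-6π electrocyclisation onto the C-4 oxygen (formal [3+3]), giving pyran B; no stereocentre is formed.

Step 3
Reactants: 7 N-methylflindersine
Product: 8 (3S,4S)-3,4-epoxy-2,2,6-trimethyl-3,4-dihydro-2H-pyrano[3,2-c]quinolin-5(6H)-one
Conditions: (S,S)-Mn(salen)Cl (Jacobsen catalyst, 4 mol %), 4-phenylpyridine N-oxide (20 mol %), aq NaOCl (pH 11.3), CH2Cl2, 0 °C; short basic-alumina plug, used at once
Reagents that add atoms: sodium hypochlorite, [Na+].[O-]Cl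
Why: In this Jacobsen–Katsuki epoxidation the cis, aryl-conjugated alkene next to a gem-dimethyl group is the best substrate class, and the catalyst delivers oxygen to one face, so C-3 (= C-b of the target) is set as S.

Step 4
Reactants: 8 (3S,4S)-epoxide
Product: 9 (3S,4R)-3-hydroxy-4-methoxy-2,2,6-trimethyl-3,4-dihydro-2H-pyrano[3,2-c]quinolin-5(6H)-one
Conditions: MeOH, PPTS (5 mol %), 0 °C
Reagents that add atoms: methanol, CO
Why: Acid-catalysed epoxide opening occurs only at the benzylic C-4 (cation stabilised by the vinylogous ring oxygen), mainly anti; the C-3–O bond is untouched so 3S is kept, and the C-4 configuration does not matter because that centre is ionised in step 9.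

Step 5
Reactants: 4 4-hydroxy-1-methylquinolin-2(1H)-one
Product: 10 4-chloro-1-methyl-2-oxo-1,2-dihydroquinoline-3-carbaldehyde
Conditions: POCl3 (4 equiv), DMF, 0 → 70 °C; then ice–water
Reagents that add atoms: N,N-dimethylformamide, CN(C)C=O; phosphoryl chloride, O=P(Cl)(Cl)Cl; water, O
Why: Vilsmeier–Haack formylation of the nucleophilic C-3 is accompanied by deoxychlorination of the vinylogous acid OH, and the N-methyl lactam carbonyl is retained; no stereocentre is formed.

Step 6
Reactants: 11 chloromethyl methyl ether
Product: 12 (methoxymethyl)triphenylphosphonium chloride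
Conditions: PPh3, toluene, 50 °C
Reagents that add atoms: triphenylphosphine, c1ccc(cc1)P(c1ccccc1)c1ccccc1
Why: SN2 quaternisation of the phosphine by a very reactive α-chloro ether gives the salt, which precipitates.

Step 7
Reactants: 10 4-chloro-1-methyl-2-oxo-1,2-dihydroquinoline-3-carbaldehyde; 12 (methoxymethyl)triphenylphosphonium chloride
Product: 14 4-chloro-3-(2-methoxyethenyl)-1-methylquinolin-2(1H)-one (E/Z mixture), via methoxymethylenetriphenylphosphorane 13 (not isolated)
Conditions: 12, NaHMDS, THF, 0 °C; then 10, −78 → 0 °C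
Reagents that add atoms: none
Why: Wittig methoxymethylenation is faster at the aldehyde than attack at C-4–Cl at low temperature with a non-nucleophilic base, and it makes the former formyl carbon (C-a) the nucleophilic β-carbon of an enol ether; both alkene isomers converge later.

Step 8
Reactants: 9 (3S,4R)-hydroxy methyl ether; 14 4-chloro-3-(2-methoxyethenyl)-1-methylquinolin-2(1H)-one
Product: 15 4-{[(3S,4R)-4-methoxy-2,2,6-trimethyl-5-oxo-3,4,5,6-tetrahydro-2H-pyrano[3,2-c]quinolin-3-yl]oxy}-3-(2-methoxyethenyl)-1-methylquinolin-2(1H)-one (E/Z mixture)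
Conditions: 9, KHMDS, 18-crown-6, THF, −20 °C; then 14, → 40 °C
Reagents that add atoms: none
Why: SNAr (addition–elimination) of the alkoxide at C-4 of the 4-chloro-2-quinolone, a vinylogous carbamoyl chloride, joins the two halves through oxygen; the carbinol C–O bond is not broken so C-b stays S.

Step 9
Reactants: 15 aryl ether
Product: 17 cis-fused bis(pyranoquinolinone) carbaldehyde (target skeleton with CHO in place of the 2-methylprop-1-enyl group; C-a R; C-b S; C-c S), via pentacyclic dimethyl acetal 16 (not isolated)
Conditions: TMSOTf (20 mol %), 2,6-di-tert-butyl-4-methylpyridine (30 mol %), CH2Cl2, −78 → −40 °C; then 1 M HCl, THF, rt; then DBU (20 mol %), CH2Cl2, rt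
Reagents that add atoms: water, O
Why: In this intramolecular Mukaiyama-type alkylation TMSOTf ionises only the benzylic C-4 methoxy group and the enol ether attacks the cation through C-a; the planar O–C=C–C tether reaches only the face syn to the C-b–O bond, so C-c is set cis-fused, and C-a, being α to the aldehyde, is equilibrated by DBU to the convex-face isomer anti to the C-c–aryl bond.

Step 10
Reactants: 18 2-iodopropane
Product: 19 isopropyltriphenylphosphonium iodide
Conditions: PPh3, MeCN, sealed tube, 100 °C
Reagents that add atoms: triphenylphosphine, c1ccc(cc1)P(c1ccccc1)c1ccccc1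
Why: SN2 quaternisation of triphenylphosphine by the secondary iodide is slow but clean at this temperature.

Step 11
Reactants: 17 pentacyclic aldehyde; 19 isopropyltriphenylphosphonium iodide
Product: 21 target CNP0107253.2 (C-a R; C-b S; C-c S), via isopropylidenetriphenylphosphorane 20 (not isolated)
Conditions: 19 (1.6 equiv), KHMDS (1.5 equiv), THF, 0 °C; then 17, −78 °C → rt
Reagents that add atoms: none
Why: Wittig olefination with the non-stabilised isopropylidene ylide converts CHO into CH=CMe2 without touching the lactam carbonyls or aryl ethers, and any base-induced epimerisation at C-a is harmless because 17 already has the thermodynamic configuration.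

## Compound list
1 | N-methylaniline | CNc1ccccc1 | starting material
2 | malonic acid | OC(=O)CC(=O)O | starting material
3 | N-methyl-N-phenylmalonamic acid | CN(c1ccccc1)C(=O)CC(=O)O | intermediate
4 | 4-hydroxy-1-methylquinolin-2(1H)-one | Cn1c(=O)cc(O)c2ccccc12 | intermediate
5 | 3-methylbut-2-enal | CC(C)=CC=O | starting material
6 | 1-methyl-3-(3-methylbut-2-enylidene)quinoline-2,4(1H,3H)-dione | CC(C)=CC=C1C(=O)c2ccccc2N(C)C1=O | intermediate
7 | N-methylflindersine | CC1(C)C=Cc2c(O1)c1ccccc1n(C)c2=O | intermediate
8 | (3S,4S)-3,4-epoxy-2,2,6-trimethyl-3,4-dihydro-2H-pyrano[3,2-c]quinolin-5(6H)-one | O1[C@H]2[C@@H]1c1c(c3ccccc3n(C)c1=O)OC2(C)C | intermediate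
9 | (3S,4R)-3-hydroxy-4-methoxy-2,2,6-trimethyl-3,4-dihydro-2H-pyrano[3,2-c]quinolin-5(6H)-one | O[C@H]1[C@H](OC)c2c(OC1(C)C)c1ccccc1n(C)c2=O | intermediate
10 | 4-chloro-1-methyl-2-oxo-1,2-dihydroquinoline-3-carbaldehyde | O=Cc1c(Cl)c2ccccc2n(C)c1=O | intermediate
11 | chloromethyl methyl ether | COCCl | starting material
12 | (methoxymethyl)triphenylphosphonium chloride | COC[P+](c1ccccc1)(c1ccccc1)c1ccccc1.[Cl-] | intermediate
13 | methoxymethylenetriphenylphosphorane | COC=P(c1ccccc1)(c1ccccc1)c1ccccc1 | intermediate
14 | 4-chloro-3-(2-methoxyethenyl)-1-methylquinolin-2(1H)-one (E/Z mixture) | COC=Cc1c(Cl)c2ccccc2n(C)c1=O | intermediate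
15 | aryl ether from 9 and 14 (3S,4R; E/Z mixture) | COC=Cc1c(O[C@H]2[C@H](OC)c3c(OC2(C)C)c2ccccc2n(C)c3=O)c2ccccc2n(C)c1=O | intermediate
16 | pentacyclic dimethyl acetal (C-b S, C-c S, epimers at C-a) | COC(OC)C1c2c(c3ccccc3n(C)c2=O)O[C@H]2[C@@H]1c1c(c3ccccc3n(C)c1=O)OC2(C)C | intermediate
17 | pentacyclic aldehyde (C-a R, C-b S, C-c S) | O=C[C@H]1c2c(c3ccccc3n(C)c2=O)O[C@H]2[C@@H]1c1c(c3ccccc3n(C)c1=O)OC2(C)C | intermediate
18 | 2-iodopropane | CC(C)I | starting material
19 | isopropyltriphenylphosphonium iodide | CC(C)[P+](c1ccccc1)(c1ccccc1)c1ccccc1.[I-] | intermediate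
20 | isopropylidenetriphenylphosphorane | CC(C)=P(c1ccccc1)(c1ccccc1)c1ccccc1 | intermediate
21 | CNP0107253.2 (C-a R, C-b S, C-c S) | CC(C)=C[C@H]1c2c(c3ccccc3n(C)c2=O)O[C@H]2[C@@H]1c1c(c3ccccc3n(C)c1=O)OC2(C)C | target

## Step count
Total step count: 11.
Longest linear sequence: 7 (steps 1, 2, 3, 4, 8, 9, 11). The other arm to the union is steps 1, 5 and 7. Steps 6 and 10 are side branches.

## Steps most likely to fail

**Step 8.** The alkoxide of 9 is hindered, and chloride 14 has lost the activating formyl group. Warming the alkoxide may also trigger a Smiles-type pyrano-to-furo isomerisation.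
Fallback: this sets out from 9 and 10 and comes back at 15. The alkoxide of 9 (NaH, THF, 0 °C) is first joined to the doubly activated chloride 10, which reacts well below room temperature. This gives the 4-aryloxy-2-oxoquinoline-3-carbaldehyde F1. The enol ether is installed only afterwards, by treating that aldehyde with ylide 13 at −78 °C, which gives 15.

**Step 9.** The cation can lose the C-b proton to give an achiral 3-aryloxy-2H-pyran. If that pyran is reprotonated, the only source of chirality is eroded. The enol ether can also be consumed by adventitious acid.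
Fallback: this sets out from 8 and 14 and comes back at 17. The order of bond formation is reversed. Epoxide 8 and enol ether 14 undergo a Lewis-acid formal [3+2] annulation (BF3·OEt2 cat., CH2Cl2, −78 °C). C-a attacks the opened benzylic carbon, and the liberated C-b oxygen traps the oxocarbenium ion. Only the cis-fused five-membered ring can close, which gives the cis-fused 2-methoxytetrahydrofuran acetal F2. Aqueous HCl/THF converts it into the lactol F3. K2CO3 in DMF then opens the lactol, and the C-b alkoxide displaces the 4-chloride intramolecularly (SNAr). The aldehyde is equilibrated at C-a under the same conditions, giving 17.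

**Step 11.** A bulky, basic ylide has to react with a hindered, enolisable α-branched aldehyde.
Fallback: this sets out from 17 and comes back at 21. The aldehyde is methylenated with the small ylide Ph3P=CH2 (from MePPh3Br and KHMDS, THF, −78 °C → rt) to give the vinyl analogue F4. The gem-dimethyl terminus is then introduced by olefin cross-metathesis (Grubbs II, neat 2-methylbut-2-ene, 40 °C), which gives 21.

## Further compounds
F1 | step 8 | 4-{[(3S,4R)-4-methoxy-2,2,6-trimethyl-5-oxo-3,4,5,6-tetrahydro-2H-pyrano[3,2-c]quinolin-3-yl]oxy}-1-methyl-2-oxo-1,2-dihydroquinoline-3-carbaldehyde | O=Cc1c(O[C@H]2[C@H](OC)c3c(OC2(C)C)c2ccccc2n(C)c3=O)c2ccccc2n(C)c1=O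
F2 | step 9 | cis-fused 2-methoxytetrahydrofuran acetal from 8 and 14 (C-b S, C-c S) | COC1O[C@H]2[C@@H](C1c1c(Cl)c3ccccc3n(C)c1=O)c1c(OC2(C)C)c2ccccc2n(C)c1=O
F3 | step 9 | lactol derived from F2 | OC1O[C@H]2[C@@H](C1c1c(Cl)c3ccccc3n(C)c1=O)c1c(OC2(C)C)c2ccccc2n(C)c1=O
F4 | step 11 | vinyl analogue of 21 (CH=CH2 at C-a) | C=C[C@H]1c2c(c3ccccc3n(C)c2=O)O[C@H]2[C@@H]1c1c(c3ccccc3n(C)c1=O)OC2(C)C
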